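**Plan**
Retrosynthesis: the C5 ester is cut first (acid 20). The 1,2-epoxide is traced back through a trans-1,2-diol and a 2-hydroxy-1-ketone to a 2-hydroxycyclopentene with a C8a=C1 double bond. The ring-fusion bond C3a–C8a and the bond C1–C2 are then cut together, which opens both rings to the acyclic enynone 12. Compound 12 is cut at C3a=C3 (Wittig) and C4–C5 (allylboration).
Enabling feature: in the five-membered ring, C3a–C3H2–C2(CH3)–O reads as an (E)-methyl enone (C3a is the β-carbon, C2 the carbonyl carbon, its oxygen the later epoxide oxygen). C8a–C1H reads as a terminal alkyne. The five seven-ring atoms C4–C8 between C3a and C8a form a tether that already carries C4, C5 and C7.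
Forward order: chiral-pool alkyne aldehyde (C6–C8, C8a, C1), then C4/C5 by allylboration, then the enynone. One nickel-mediated reductive [3+2] cycloaddition closes the seven-membered and then the five-membered ring. An oxygen relay over C1/C2/C8a follows (epoxidation, 1,2-hydride shift, directed reduction, mesylate closure), then desilylation, esterification and debenzylation.
Stereochemistry: C7 comes from (S)-mevalonolactone; C5 and C4 from reagent-controlled (E)-allylboration; C3a from C4 and C2 from C3a in the cycloaddition; C8a from the stereospecific hydride shift (trans ring fusion); C1 from hydroxyl-directed reduction followed by SN2 inversion.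

Key step: step 8

Remark: azulene numbering is used for the core (five-membered ring C1, C2, C3, C3a, C8a; seven-membered ring C3a, C4–C8, C8a), which makes the target (1S,2R,3aR,4S,5R,7R,8aS); (S)-mevalonolactone, (−)-Ipc2BOMe and acid 20 are taken as purchasable.

Step 1
Reactants: 1 (S)-mevalonolactone
Product: 2 (4S)-4-methyl-4-(triethylsilyloxy)oxan-2-one
Conditions: TESOTf, 2,6-lutidine, CH2Cl2, 0 °C
Reagents that add atoms: triethylsilyl trifluoromethanesulfonate CC[Si](CC)(CC)OS(=O)(=O)C(F)(F)F
Why: Silyl triflate with a hindered base is the standard silylation of a tertiary alcohol, and the ether later prevents oxa-Michael addition of this hydroxyl to the enone.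

Step 2
Reactants: 2 (4S)-4-methyl-4-(triethylsilyloxy)oxan-2-one
Product: 3 (4S)-4-methyl-4-(triethylsilyloxy)oxan-2-ol (lactol, anomer mixture)
Conditions: i-Bu2AlH, CH2Cl2, −78 °C; Rochelle salt work-up
Reagents that add atoms: none
Why: Partial reduction of a δ-lactone at low temperature should stop at the tetrahedral aluminium alkoxide, which gives the lactol on work-up.

Step 3
Reactants: 3 (4S)-4-methyl-4-(triethylsilyloxy)oxan-2-ol
Product: 4 (3R)-3-methyl-3-(triethylsilyloxy)hex-5-yn-1-ol
Conditions: dimethyl (1-diazo-2-oxopropyl)phosphonate, K2CO3, MeOH, 0 °C to rt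
Reagents that add atoms: dimethyl (1-diazo-2-oxopropyl)phosphonate CC(=O)C(=[N+]=[N-])P(=O)(OC)OC
Why: In the Ohira–Bestmann homologation the lactol reacts through its open hydroxy aldehyde form, so the former lactone carbon becomes the internal alkyne carbon (later C8a) and the reagent supplies the terminal carbon (later C1) without touching the stereocentre.

Step 4
Reactants: 4 (3R)-3-methyl-3-(triethylsilyloxy)hex-5-yn-1-ol
Product: 5 (3R)-3-methyl-3-(triethylsilyloxy)hex-5-ynal
Conditions: Dess–Martin periodinane, CH2Cl2, 0 °C to rt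
Reagents that add atoms: none
Why: Dess–Martin oxidation converts the primary alcohol into the aldehyde under near-neutral conditions that should leave the alkyne and the tertiary silyl ether intact.

Step 5
Reactants: 5 (3R)-3-methyl-3-(triethylsilyloxy)hex-5-ynal; 6 (E)-4-methylpent-2-ene
Product: 8 (3S,4R,6R)-6-methyl-3-(propan-2-yl)-6-(triethylsilyloxy)non-1-en-8-yn-4-ol, via allylborane reagent 7 (not isolated)
Conditions: 6, n-BuLi, KOt-Bu, THF, −78 to −50 °C; (−)-Ipc2BOMe, −78 °C; BF3·OEt2; 5, −78 °C; then NaOH, H2O2, 0 °C to rt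
Reagents that add atoms: none
Why: In this Brown-type γ-substituted allylboration the (E)-allylborane should react through a closed Zimmerman–Traxler chair in which the E geometry gives the 3,4-anti product and the isopinocampheyl groups derived from (+)-α-pinene direct attack to the si face of the aldehyde, which sets C5 (R) and C4 (S) of the target under reagent control.

Step 6
Reactants: 8 (3S,4R,6R)-6-methyl-3-(propan-2-yl)-6-(triethylsilyloxy)non-1-en-8-yn-4-ol
Product: 9 (3S,4R,6R)-4-(tert-butyldimethylsilyloxy)-6-methyl-3-(propan-2-yl)-6-(triethylsilyloxy)non-1-en-8-yne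
Conditions: TBSOTf, 2,6-lutidine, CH2Cl2, −78 to 0 °C
Reagents that add atoms: tert-butyldimethylsilyl trifluoromethanesulfonate CC(C)(C)[Si](C)(C)OS(=O)(=O)C(F)(F)F
Why: Silyl triflate silylation of the hindered secondary alcohol masks the later C5 oxygen against β-elimination, cation capture and sulfonylation in the steps that follow.

Step 7
Reactants: 9 (3S,4R,6R)-4-(tert-butyldimethylsilyloxy)-6-methyl-3-(propan-2-yl)-6-(triethylsilyloxy)non-1-en-8-yne; 10 1-(triphenyl-λ5-phosphanylidene)propan-2-one
Product: 12 (3E,5S,6R,8R)-6-(tert-butyldimethylsilyloxy)-8-methyl-5-(propan-2-yl)-8-(triethylsilyloxy)undec-3-en-10-yn-2-one, via aldehyde 11 (not isolated)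
Conditions: O3, CH2Cl2, −78 °C (stopped at alkene consumption); PPh3, −78 °C to rt; then 10, CH2Cl2, 40 °C
Reagents that add atoms: none
Why: Ozone should cleave the monosubstituted alkene much faster than the terminal alkyne, and the stabilised Wittig ylide then converts the α-branched aldehyde into the (E)-enone under conditions too mild to epimerise C4.

Step 8
Reactants: 12 (3E,5S,6R,8R)-6-(tert-butyldimethylsilyloxy)-8-methyl-5-(propan-2-yl)-8-(triethylsilyloxy)undec-3-en-10-yn-2-one
Product: 13 (2R,3aS,4S,5R,7R)-5-(tert-butyldimethylsilyloxy)-2,7-dimethyl-4-(propan-2-yl)-7-(triethylsilyloxy)-2,3,3a,4,5,6,7,8-octahydroazulen-2-ol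
Conditions: Ni(COD)2 (20 mol%), PBu3 (40 mol%), Et3B (3 equiv), MeOH/THF 8:1, 0.02 M, degassed, 50 °C
Reagents that add atoms: none
Why: Proposed new method: zerovalent nickel binds the alkyne and the s-cis enone of 12 and couples them oxidatively, forming C8a–C3a and an oxa-nickelacycle (alkenyl–nickel at C1, O-bound enolate of the C2 ketone); methanol protonates the enolate at C3, the alkenyl–nickel bond adds to the C2 ketone to form C1–C2, and Et3B returns the divalent nickel alkoxide to zerovalent nickel. The closest known reaction type is the nickel-catalysed reductive [3+2] cycloaddition of enals or enones with alkynes to cyclopentenols, known intermolecularly and for tethers that close a five-membered carbocycle; the seven-membered tether ring is the extension proposed here and is argued from the same metallacycle mechanism. The seven-membered ring closes in a 7-exo mode with respect to both π systems (C1 and C3 stay outside the ring), helped by three substituted tether atoms (C4, C5 and quaternary C7), and the cyclopentene closes by 5-exo-trig addition of C1 to the C2 carbonyl. C3a is controlled by C4: the tether through C5 must lie on the attacked enone face, so H-4 takes the in-plane position and the isopropyl group the position anti to the incoming alkyne, which places H-3a cis to the isopropyl group. C2 is controlled by C3a: in the four-centre insertion the carbonyl oxygen stays on nickel on the face of the new ring away from the C3a–C4 bond, so the C2 hydroxyl should end cis to H-3a and the methyl group trans. The step needs intramolecular enone–alkyne coupling to beat alkyne oligomerisation and ketone insertion to beat protonolysis of the alkenyl–nickel bond; high dilution, the fixed cis relation of nickel and C3a across C8a=C1 and chelation of the ketone in the metallacycle should secure both.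

Step 9
Reactants: 13 (2R,3aS,4S,5R,7R)-5-(tert-butyldimethylsilyloxy)-2,7-dimethyl-4-(propan-2-yl)-7-(triethylsilyloxy)-2,3,3a,4,5,6,7,8-octahydroazulen-2-ol
Product: 14 (1R,2R,3aS,4S,5R,7S,8aS)-5-(tert-butyldimethylsilyloxy)-1,8a-epoxy-2,7-dimethyl-4-(propan-2-yl)-7-(triethylsilyloxy)decahydroazulen-2-ol
Conditions: VO(acac)2 (cat.), t-BuOOH, CH2Cl2, 0 °C to rt
Reagents that add atoms: tert-butyl hydroperoxide CC(C)(C)OO
Why: Vanadium-catalysed hydroxyl-directed epoxidation should deliver oxygen to the C8a=C1 bond on the face of the tertiary allylic C2 hydroxyl, which is also the face of H-3a.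

Step 10
Reactants: 14 (1R,2R,3aS,4S,5R,7S,8aS)-5-(tert-butyldimethylsilyloxy)-1,8a-epoxy-2,7-dimethyl-4-(propan-2-yl)-7-(triethylsilyloxy)decahydroazulen-2-ol
Product: 15 (2R,3aS,4S,5R,7R,8aS)-5-(tert-butyldimethylsilyloxy)-2-hydroxy-2,7-dimethyl-4-(propan-2-yl)-7-(triethylsilyloxy)octahydroazulen-1(2H)-one
Conditions: BF3·OEt2 (0.2 equiv), CH2Cl2, −78 to −40 °C
Reagents that add atoms: none
Why: In this Meinwald rearrangement the Lewis acid opens the epoxide at the tertiary ring-fusion carbon C8a and the C1 hydrogen migrates to C8a anti to the departing oxygen, which gives the C1 ketone and places H-8a trans to H-3a, while ring contraction would need a cyclobutane and is disfavoured.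

Step 11
Reactants: 15 (2R,3aS,4S,5R,7R,8aS)-5-(tert-butyldimethylsilyloxy)-2-hydroxy-2,7-dimethyl-4-(propan-2-yl)-7-(triethylsilyloxy)octahydroazulen-1(2H)-one
Product: 16 (1R,2R,3aR,4S,5R,7R,8aS)-5-(tert-butyldimethylsilyloxy)-2,7-dimethyl-4-(propan-2-yl)-7-(triethylsilyloxy)decahydroazulene-1,2-diol
Conditions: Me4NBH(OAc)3, MeCN/AcOH, −30 °C
Reagents that add atoms: none
Why: In this hydroxyl-directed (Saksena–Evans type) reduction the C2 hydroxyl exchanges onto boron and should deliver hydride to the adjacent ketone on its own face, so the new C1 hydroxyl ends trans to the C2 hydroxyl.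

Step 12
Reactants: 16 (1R,2R,3aR,4S,5R,7R,8aS)-5-(tert-butyldimethylsilyloxy)-2,7-dimethyl-4-(propan-2-yl)-7-(triethylsilyloxy)decahydroazulene-1,2-diol
Product: 18 (1S,2R,3aR,4S,5R,7R,8aS)-5-(tert-butyldimethylsilyloxy)-1,2-epoxy-2,7-dimethyl-4-(propan-2-yl)-7-(triethylsilyloxy)decahydroazulene, via mesylate 17 (not isolated)
Conditions: MsCl, Et3N, CH2Cl2, −10 °C; then K2CO3, MeOH, rt
Reagents that add atoms: none
Why: The secondary C1 hydroxyl is sulfonylated selectively over the tertiary C2 hydroxyl, and intramolecular Williamson-type SN2 closure by the C2 alkoxide with inversion at C1 should give the cis-fused epoxide on the face of H-3a.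

Step 13
Reactants: 18 (1S,2R,3aR,4S,5R,7R,8aS)-5-(tert-butyldimethylsilyloxy)-1,2-epoxy-2,7-dimethyl-4-(propan-2-yl)-7-(triethylsilyloxy)decahydroazulene
Product: 19 (1S,2R,3aR,4S,5R,7R,8aS)-1,2-epoxy-2,7-dimethyl-4-(propan-2-yl)decahydroazulene-5,7-diol
Conditions: Bu4NF, THF, rt to 40 °C
Reagents that add atoms: none
Why: Fluoride-mediated desilylation should remove both silyl ethers without opening the epoxide, which cannot be reached from the rear by either hydroxyl.

Step 14
Reactants: 19 (1S,2R,3aR,4S,5R,7R,8aS)-1,2-epoxy-2,7-dimethyl-4-(propan-2-yl)decahydroazulene-5,7-diol; 20 3-(benzyloxy)-4-methoxybenzoic acid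
Product: 21 (1S,2R,3aR,4S,5R,7R,8aS)-1,2-epoxy-7-hydroxy-2,7-dimethyl-4-(propan-2-yl)decahydroazulen-5-yl 3-(benzyloxy)-4-methoxybenzoate
Conditions: EDC·HCl, DMAP, CH2Cl2, rt
Reagents that add atoms: none
Why: Steglich esterification should acylate the only secondary hydroxyl (C5) while the tertiary C7 hydroxyl is too hindered to react and the benzyl ether keeps the phenol out of the coupling.

Step 15
Reactants: 21 (1S,2R,3aR,4S,5R,7R,8aS)-1,2-epoxy-7-hydroxy-2,7-dimethyl-4-(propan-2-yl)decahydroazulen-5-yl 3-(benzyloxy)-4-methoxybenzoate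
Product: 22 (1S,2R,3aR,4S,5R,7R,8aS)-1,2-epoxy-7-hydroxy-2,7-dimethyl-4-(propan-2-yl)decahydroazulen-5-yl 3-hydroxy-4-methoxybenzoate (target, CNP0106636.1)
Conditions: H2 (1 atm), 10% Pd on carbon, EtOAc, rt
Reagents that add atoms: none
Why: Hydrogenolysis cleaves the aryl benzyl ether, and the non-benzylic trisubstituted epoxide and the ester should survive neutral conditions.

**Compound list**
1 | (S)-mevalonolactone, (4S)-4-hydroxy-4-methyloxan-2-one | C[C@]1(O)CCOC(=O)C1 | starting material
2 | (4S)-4-methyl-4-(triethylsilyloxy)oxan-2-one | C[C@]1(O[Si](CC)(CC)CC)CCOC(=O)C1 | intermediate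
3 | (4S)-4-methyl-4-(triethylsilyloxy)oxan-2-ol (anomer mixture) | C[C@]1(O[Si](CC)(CC)CC)CCOC(O)C1 | intermediate
4 | (3R)-3-methyl-3-(triethylsilyloxy)hex-5-yn-1-ol | C#CC[C@@](C)(O[Si](CC)(CC)CC)CCO | intermediate
5 | (3R)-3-methyl-3-(triethylsilyloxy)hex-5-ynal | C#CC[C@@](C)(O[Si](CC)(CC)CC)CC=O | intermediate
6 | (E)-4-methylpent-2-ene | C/C=C/C(C)C | starting material
7 | (E)-(4-methylpent-2-en-1-yl)bis(isopinocampheyl)borane, isopinocampheyl groups from (+)-α-pinene | CC(C)/C=C/CB([C@@H]1C[C@@H]2C[C@H]([C@H]1C)C2(C)C)[C@@H]1C[C@@H]2C[C@H]([C@H]1C)C2(C)C | intermediate (not isolated)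
8 | (3S,4R,6R)-6-methyl-3-(propan-2-yl)-6-(triethylsilyloxy)non-1-en-8-yn-4-ol | O[C@H](C[C@](C)(O[Si](CC)(CC)CC)CC#C)[C@@H](C(C)C)C=C | intermediate
9 | (3S,4R,6R)-4-(tert-butyldimethylsilyloxy)-6-methyl-3-(propan-2-yl)-6-(triethylsilyloxy)non-1-en-8-yne | CC(C)(C)[Si](C)(C)O[C@H](C[C@](C)(O[Si](CC)(CC)CC)CC#C)[C@@H](C(C)C)C=C | intermediate
10 | 1-(triphenyl-λ5-phosphanylidene)propan-2-one | CC(=O)C=P(c1ccccc1)(c1ccccc1)c1ccccc1 | starting material
11 | (2R,3R,5R)-3-(tert-butyldimethylsilyloxy)-5-methyl-2-(propan-2-yl)-5-(triethylsilyloxy)oct-7-ynal | CC(C)(C)[Si](C)(C)O[C@H](C[C@](C)(O[Si](CC)(CC)CC)CC#C)[C@@H](C(C)C)C=O | intermediate (not isolated)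
12 | (3E,5S,6R,8R)-6-(tert-butyldimethylsilyloxy)-8-methyl-5-(propan-2-yl)-8-(triethylsilyloxy)undec-3-en-10-yn-2-one | CC(C)(C)[Si](C)(C)O[C@H](C[C@](C)(O[Si](CC)(CC)CC)CC#C)[C@@H](C(C)C)/C=C/C(C)=O | intermediate
13 | (2R,3aS,4S,5R,7R)-5-(tert-butyldimethylsilyloxy)-2,7-dimethyl-4-(propan-2-yl)-7-(triethylsilyloxy)-2,3,3a,4,5,6,7,8-octahydroazulen-2-ol (C2–OH cis to H-3a, H-3a cis to the isopropyl group) | CC(C)(C)[Si](C)(C)O[C@@H]1C[C@](C)(O[Si](CC)(CC)CC)CC2=C[C@](C)(O)C[C@H]2[C@@H]1C(C)C | intermediate
14 | (1R,2R,3aS,4S,5R,7S,8aS)-5-(tert-butyldimethylsilyloxy)-1,8a-epoxy-2,7-dimethyl-4-(propan-2-yl)-7-(triethylsilyloxy)decahydroazulen-2-ol (epoxide cis to C2–OH) | CC(C)(C)[Si](C)(C)O[C@@H]1C[C@](C)(O[Si](CC)(CC)CC)C[C@]23O[C@@H]3[C@](C)(O)C[C@H]2[C@@H]1C(C)C | intermediate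
15 | (2R,3aS,4S,5R,7R,8aS)-5-(tert-butyldimethylsilyloxy)-2-hydroxy-2,7-dimethyl-4-(propan-2-yl)-7-(triethylsilyloxy)octahydroazulen-1(2H)-one (trans-fused) | CC(C)(C)[Si](C)(C)O[C@@H]1C[C@](C)(O[Si](CC)(CC)CC)C[C@@H]2C(=O)[C@](C)(O)C[C@H]2[C@@H]1C(C)C | intermediate
16 | (1R,2R,3aR,4S,5R,7R,8aS)-5-(tert-butyldimethylsilyloxy)-2,7-dimethyl-4-(propan-2-yl)-7-(triethylsilyloxy)decahydroazulene-1,2-diol (trans-diol) | CC(C)(C)[Si](C)(C)O[C@@H]1C[C@](C)(O[Si](CC)(CC)CC)C[C@@H]2[C@@H](O)[C@](C)(O)C[C@H]2[C@@H]1C(C)C | intermediate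
17 | 1-O-methanesulfonate of 16 | CC(C)(C)[Si](C)(C)O[C@@H]1C[C@](C)(O[Si](CC)(CC)CC)C[C@@H]2[C@@H](OS(C)(=O)=O)[C@](C)(O)C[C@H]2[C@@H]1C(C)C | intermediate (not isolated)
18 | (1S,2R,3aR,4S,5R,7R,8aS)-5-(tert-butyldimethylsilyloxy)-1,2-epoxy-2,7-dimethyl-4-(propan-2-yl)-7-(triethylsilyloxy)decahydroazulene | CC(C)(C)[Si](C)(C)O[C@@H]1C[C@](C)(O[Si](CC)(CC)CC)C[C@H]2[C@@H](C[C@@]3(C)O[C@@H]23)[C@@H]1C(C)C | intermediate
19 | (1S,2R,3aR,4S,5R,7R,8aS)-1,2-epoxy-2,7-dimethyl-4-(propan-2-yl)decahydroazulene-5,7-diol | O[C@@H]1C[C@](C)(O)C[C@H]2[C@@H](C[C@@]3(C)O[C@@H]23)[C@@H]1C(C)C | intermediate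
20 | 3-(benzyloxy)-4-methoxybenzoic acid | COc1ccc(C(=O)O)cc1OCc1ccccc1 | starting material
21 | (1S,2R,3aR,4S,5R,7R,8aS)-1,2-epoxy-7-hydroxy-2,7-dimethyl-4-(propan-2-yl)decahydroazulen-5-yl 3-(benzyloxy)-4-methoxybenzoate | COc1ccc(C(=O)O[C@@H]2C[C@](C)(O)C[C@H]3[C@@H](C[C@@]4(C)O[C@@H]34)[C@@H]2C(C)C)cc1OCc1ccccc1 | intermediate
22 | (1S,2R,3aR,4S,5R,7R,8aS)-1,2-epoxy-7-hydroxy-2,7-dimethyl-4-(propan-2-yl)decahydroazulen-5-yl 3-hydroxy-4-methoxybenzoate | COc1ccc(C(=O)O[C@@H]2C[C@](C)(O)C[C@H]3[C@@H](C[C@@]4(C)O[C@@H]34)[C@@H]2C(C)C)cc1O | target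

**Step count**
Total steps: 15. Longest linear sequence: 15 steps (1 to 22).

**Steps most likely to fail**

Step 8 (bears the label). The oxidative cyclisation across a five-atom tether may be slower than alkyne oligomerisation or simple reduction of the enone. Protonolysis of the alkenyl–nickel bond may outrun insertion of the ketone, and facial selectivity at C3a or C2 may be low. Fallback with known chemistry, from 12: anti-Markovnikov hydration of the terminal alkyne (RuClCp(dppm), aqueous 2-propanol, 100 °C) would give the keto aldehyde F1. A pyrrolidine-type secondary amine would then close the seven-membered ring by intramolecular enamine Michael addition to the enone, giving the cycloheptane keto aldehyde F2. A triazolium-derived N-heterocyclic carbene would close the five-membered ring by intramolecular crossed benzoin reaction, which gives the α-hydroxy ketone 15, where the route is rejoined. The two bonds are then made by ionic steps rather than through a metallacycle, and C8a can be equilibrated next to the C1 carbonyl.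

Step 10. The C8a cation may be captured across the ring by the C5 silyl ether oxygen, the product may undergo an α-ketol shift, or C8a may epimerise under acid. Fallback, from 13, avoiding cationic chemistry: hydroboration–oxidation (BH3·THF; NaOH, H2O2) of the C8a=C1 bond would give the diol F3, expected from the less hindered face and therefore cis-fused. Dess–Martin oxidation of the secondary hydroxyl would give the cis-fused hydroxy ketone F4. Base equilibration at C8a (DBU, toluene) should then lead to the trans-fused ketone 15, where the route is rejoined; this relies on thermodynamic control of the ring fusion, not on a stereospecific shift.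

Step 11. Hydride may enter from the lower face if hydroxyl direction through the five-membered boron chelate is poor, which would give the cis-diol. Fallback, from 15: the facial bias is accepted and the ketone is reduced without direction (LiBH(s-Bu)3, THF, −78 °C) to the cis-diol F5. This is converted into the cyclic orthoacetate F6 (MeC(OMe)3, pyridinium p-toluenesulfonate). Acetyl bromide opens F6 at the secondary C1 with inversion to the bromo acetate F7. K2CO3 in MeOH then removes the acetate, and the C2 alkoxide displaces bromide with a second inversion to give the epoxide 18, where the route is rejoined.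

Further compounds
F1 | step 8 | (3E,5S,6R,8R)-6-(tert-butyldimethylsilyloxy)-8-methyl-10-oxo-5-(propan-2-yl)-8-(triethylsilyloxy)undec-3-enal-type keto aldehyde (C1 aldehyde in place of the alkyne of 12) | CC(C)(C)[Si](C)(C)O[C@H](C[C@](C)(O[Si](CC)(CC)CC)CCC=O)[C@@H](C(C)C)/C=C/C(C)=O
F2 | step 8 | cycloheptane keto aldehyde: 8a-formyl and 3a-(2-oxopropyl) groups trans on the seven-membered ring, other centres as in 15 | CC(C)(C)[Si](C)(C)O[C@@H]1C[C@](C)(O[Si](CC)(CC)CC)C[C@H](C=O)[C@@H](CC(C)=O)[C@@H]1C(C)C
F3 | step 10 | cis-fused decahydroazulene-1,2-diol: C1–OH, C2–OH, H-8a and H-3a all on one face, silyl ethers as in 13 | CC(C)(C)[Si](C)(C)O[C@@H]1C[C@](C)(O[Si](CC)(CC)CC)C[C@H]2[C@H](O)[C@](C)(O)C[C@H]2[C@@H]1C(C)C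
F4 | step 10 | cis-fused 2-hydroxy-1-ketone, the C8a epimer of 15 | CC(C)(C)[Si](C)(C)O[C@@H]1C[C@](C)(O[Si](CC)(CC)CC)C[C@H]2C(=O)[C@](C)(O)C[C@H]2[C@@H]1C(C)C
F5 | step 11 | trans-fused cis-1,2-diol, the C1 epimer of 16 | CC(C)(C)[Si](C)(C)O[C@@H]1C[C@](C)(O[Si](CC)(CC)CC)C[C@@H]2[C@H](O)[C@](C)(O)C[C@H]2[C@@H]1C(C)C
F6 | step 11 | cyclic methyl orthoacetate of F5 (2-methoxy-2-methyl-1,3-dioxolane fused at C1–C2, orthoester carbon as a mixture) | CC(C)(C)[Si](C)(C)O[C@@H]1C[C@](C)(O[Si](CC)(CC)CC)C[C@@H]2[C@@H]3OC(C)(OC)O[C@]3(C)C[C@H]2[C@@H]1C(C)C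
F7 | step 11 | trans bromo acetate: C1 bromide (inverted), C2 tertiary acetate | CC(C)(C)[Si](C)(C)O[C@@H]1C[C@](C)(O[Si](CC)(CC)CC)C[C@@H]2[C@@H](Br)[C@](C)(OC(C)=O)C[C@H]2[C@@H]1C(C)C
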